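**Plan**

- Cembrane numbering is used: C1 ring-fusion CH, C2 lactone carbinol, C9 acetoxy carbon, C15/C16/C17 lactone α-carbon, carbonyl and exocyclic CH2; ring alkenes C3=C4, C7=C8, C11=C12.
- Retrosynthesis: take off C17 and trade OAc for OTBS; then cut C2–C3 and O–C16 together, opening both rings to a chain with a C2 aldehyde, a C16 methyl ester and an (E)-C3 alkenyl iodide; cut this chain at C12–C13.
- Enabling feature: C2 is at once the carbinol carbon of the five-membered lactone and the ring carbon allylic to C3=C4 in the 14-membered carbocycle, with its oxygen four atoms from C16. One alkenyl addition to a C2 aldehyde therefore closes the carbocycle and leaves an alkoxide set for 5-exo lactonisation.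
- Forward: fragment A (C3–C12, from 6-methylhept-5-en-2-one and allenylboronic ester) and fragment B (C13–C16 with C1 and C2, from (E)-but-2-ene-1,4-diol and dimethyl malonate) are joined at C12–C13 by B-alkyl Suzuki coupling. C3 travels as the bromide and becomes the iodide afterwards; the carbocycle closes first and the lactone second in the same flask; C17 and the acetate come last.
- Stereochemistry: C9 from phosphoric acid-catalysed propargylboration, C1 from iridium-catalysed allylic alkylation, C2 from the chiral sulfonamide ligand on chromium during ring closure; the E alkenes from syn-carboalumination, SeO2 oxidation and syn-hydrozirconation.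

Key step: step 16

Remark: C9 is carried as the TBS ether (robust to the 110 °C halide exchange and to amide bases), and (E)-but-2-ene-1,4-diol is taken as a catalogue chemical.

**Route**

Step 1
Reactants: 1 6-methylhept-5-en-2-one
Product: 3 6-methylhept-5-en-1-yne, via enol phosphate 2 (not isolated)
Conditions: LiN(i-Pr)2 (1.1 equiv), THF, −78 °C; ClP(O)(OEt)2, −78 °C to rt; then LiN(i-Pr)2 (2.3 equiv), −78 °C to rt
Reagents that add atoms: none
Why: Kinetic deprotonation at the methyl group, O-phosphorylation and base-induced elimination of the terminal enol phosphate (Negishi methyl ketone-to-alkyne conversion) should give the terminal alkyne with the trisubstituted alkene untouched.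

Step 2
Reactants: 3 6-methylhept-5-en-1-yne
Product: 5 (1E)-1-bromo-2,6-dimethylhepta-1,5-diene, via alkenylalane 4 (not isolated)
Conditions: AlMe3 (2 equiv), Cp2ZrCl2 (20 mol%), CH2Cl2, 0 °C to rt; then N-bromosuccinimide, THF, −30 °C
Reagents that add atoms: trimethylaluminium C[Al](C)C; N-bromosuccinimide O=C1CCC(=O)N1Br
Why: Zirconocene-catalysed syn-methylalumination (Negishi carboalumination) puts the methyl on C4 and aluminium on C3, and bromodealumination with retention fixes the E geometry of C3=C4; bromide rather than iodide is installed so that C3 stays inert in the palladium coupling of step 12.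

Step 3
Reactants: 5 (1E)-1-bromo-2,6-dimethylhepta-1,5-diene
Product: 7 (2E,6E)-7-bromo-2,6-dimethylhepta-2,6-dienal, via allylic alcohol 6 (not isolated)
Conditions: SeO2 (20 mol%), t-BuOOH (3 equiv), salicylic acid (10 mol%), CH2Cl2, rt; filtered crude, then MnO2, CH2Cl2, rt
Reagents that add atoms: tert-butyl hydroperoxide CC(C)(C)OO
Why: Catalytic SeO2 allylic oxidation (Riley oxidation; ene reaction then [2,3]-shift) selects the E methyl of the electron-richer C7=C8 alkene over the bromine-deactivated one, and MnO2 carries the allylic alcohol on to the E enal.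

Step 4
Reactants: 7 (2E,6E)-7-bromo-2,6-dimethylhepta-2,6-dienal; 8 allenylboronic acid pinacol ester
Product: 10 (4R,5E,9E)-10-bromo-5,9-dimethyldeca-5,9-dien-1-yn-4-ol, via borate ester 9 (not isolated)
Conditions: (R)-TRIP [(R)-3,3′-bis(2,4,6-triisopropylphenyl)-1,1′-binaphthyl-2,2′-diyl hydrogen phosphate] (5 mol%), 4 Å molecular sieves, toluene, −20 °C; aqueous work-up
Reagents that add atoms: none
Why: Brønsted acid-catalysed propargylboration through a closed six-membered SE2′ transition state gives the homopropargylic alcohol, the phosphoric acid holding the boronate so that the allenyl terminus should add to the Re face of the enal and set C9 as R.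

Step 5
Reactants: 10 (4R,5E,9E)-10-bromo-5,9-dimethyldeca-5,9-dien-1-yn-4-ol
Product: 11 tert-butyl{[(4R,5E,9E)-10-bromo-5,9-dimethyldeca-5,9-dien-1-yn-4-yl]oxy}dimethylsilane
Conditions: TBSCl, imidazole, DMF, rt
Reagents that add atoms: tert-butyldimethylsilyl chloride CC(C)(C)[Si](C)(C)Cl
Why: Imidazole-promoted silylation of the secondary allylic alcohol gives a silyl ether that should last through hydrozirconation, the hot halide exchange and the later enolate chemistry.

Step 6
Reactants: 11 tert-butyl{[(4R,5E,9E)-10-bromo-5,9-dimethyldeca-5,9-dien-1-yn-4-yl]oxy}dimethylsilane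
Product: 12 tert-butyl{[(5R,6E,10E)-11-bromo-6,10-dimethylundeca-6,10-dien-2-yn-5-yl]oxy}dimethylsilane
Conditions: LiN(i-Pr)2 (1.1 equiv), THF, −78 °C; MeI, DMPU, −78 °C to rt
Reagents that add atoms: iodomethane CI
Why: Acetylide alkylation, in which the amide base deprotonates only the terminal alkyne (an alkyllithium is avoided because of the alkenyl bromide) and SN2 methylation supplies the C12 methyl group.

Step 7
Reactants: 12 tert-butyl{[(5R,6E,10E)-11-bromo-6,10-dimethylundeca-6,10-dien-2-yn-5-yl]oxy}dimethylsilane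
Product: 14 tert-butyl{[(2E,5R,6E,10E)-11-bromo-2-iodo-6,10-dimethylundeca-2,6,10-trien-5-yl]oxy}dimethylsilane (fragment A), via alkenylzirconocene 13 (not isolated)
Conditions: Cp2Zr(H)Cl (2.5 equiv), THF, 50 °C; then I2, THF, 0 °C
Reagents that add atoms: iodine II
Why: Hydrozirconation adds H and Zr syn across the 2-alkyne and, with excess hydride, equilibrates zirconium to the less hindered methyl-bearing C12, so iodinolysis with retention should give the E 2-iodoalkene while the alkenyl bromide and the trisubstituted alkenes stay inert.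

Step 8
Reactants: 15 (2E)-but-2-ene-1,4-diol
Product: 16 (2E)-4-[(4-methoxybenzyl)oxy]but-2-en-1-ol
Conditions: NaH (1 equiv), 15 (3 equiv), THF/DMF, 0 °C; 4-methoxybenzyl chloride, Bu4NI (cat.), rt
Reagents that add atoms: 4-methoxybenzyl chloride COc1ccc(CCl)cc1
Why: Williamson etherification of the mono-alkoxide, with excess diol keeping double alkylation low.

Step 9
Reactants: 16 (2E)-4-[(4-methoxybenzyl)oxy]but-2-en-1-ol
Product: 17 (2E)-4-[(4-methoxybenzyl)oxy]but-2-en-1-yl methyl carbonate
Conditions: ClCO2Me, pyridine, CH2Cl2, 0 °C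
Reagents that add atoms: methyl chloroformate COC(=O)Cl
Why: O-acylation of the primary allylic alcohol installs the carbonate leaving group needed for ionisation by iridium.

Step 10
Reactants: 17 (2E)-4-[(4-methoxybenzyl)oxy]but-2-en-1-yl methyl carbonate; 18 dimethyl malonate
Product: 19 dimethyl 2-{(2R)-1-[(4-methoxybenzyl)oxy]but-3-en-2-yl}propanedioate
Conditions: [Ir(cod)Cl]2 (2 mol%), (Sa,Sc,Sc)-O,O′-(1,1′-binaphthyl-2,2′-diyl)-N,N-bis(1-phenylethyl)phosphoramidite (4 mol%), TBD (8 mol%), THF, rt
Reagents that add atoms: none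
Why: Iridium-catalysed asymmetric allylic alkylation, in which the cyclometalated iridium phosphoramidite ionises the E carbonate to an allyl complex and malonate attacks the substituted terminus anti to the metal, so the branched product should form with the ligand setting the future C1 as R.

Step 11
Reactants: 19 dimethyl 2-{(2R)-1-[(4-methoxybenzyl)oxy]but-3-en-2-yl}propanedioate
Product: 20 methyl (3S)-3-{[(4-methoxybenzyl)oxy]methyl}pent-4-enoate (fragment B)
Conditions: LiCl, H2O, DMSO, 150 °C
Reagents that add atoms: none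
Why: Krapcho dealkoxycarbonylation (chloride demethylation, decarboxylation, protonation) removes one ester, and the allylic stereocentre, being β to the carbonyl, cannot epimerise (its descriptor changes from R to S by priority only).

Step 12
Reactants: 20 methyl (3S)-3-{[(4-methoxybenzyl)oxy]methyl}pent-4-enoate; 14 tert-butyl{[(2E,5R,6E,10E)-11-bromo-2-iodo-6,10-dimethylundeca-2,6,10-trien-5-yl]oxy}dimethylsilane
Product: 22 methyl (3R,6E,9R,10E,14E)-15-bromo-9-[(tert-butyldimethylsilyl)oxy]-3-{[(4-methoxybenzyl)oxy]methyl}-6,10,14-trimethylpentadeca-6,10,14-trienoate, via alkylborane 21 (not isolated)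
Conditions: 20 (1.4 equiv), 9-BBN, THF, rt; then 14, Pd(dppf)Cl2 (5 mol%), AsPh3 (10 mol%), Cs2CO3, DMF/H2O, rt
Reagents that add atoms: none
Why: B-alkyl Suzuki–Miyaura coupling, in which anti-Markovnikov hydroboration gives the primary alkylborane, zerovalent palladium inserts into the C12–I bond far faster than into the C3–Br bond at room temperature, and transmetalation and reductive elimination join C12–C13 with retention of the E geometry.

Step 13
Reactants: 22 methyl (3R,6E,9R,10E,14E)-15-bromo-9-[(tert-butyldimethylsilyl)oxy]-3-{[(4-methoxybenzyl)oxy]methyl}-6,10,14-trimethylpentadeca-6,10,14-trienoate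
Product: 23 methyl (3R,6E,9R,10E,14E)-9-[(tert-butyldimethylsilyl)oxy]-15-iodo-3-{[(4-methoxybenzyl)oxy]methyl}-6,10,14-trimethylpentadeca-6,10,14-trienoate
Conditions: CuI (10 mol%), trans-N,N′-dimethylcyclohexane-1,2-diamine (20 mol%), NaI (2 equiv), 1,4-dioxane, 110 °C
Reagents that add atoms: sodium iodide [Na+].[I-]
Why: Copper-catalysed Finkelstein-type halogen exchange of an alkenyl bromide on diamine-ligated monovalent copper should proceed with retention of alkene geometry and is driven by precipitation of NaBr from dioxane.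

Step 14
Reactants: 23 methyl (3R,6E,9R,10E,14E)-9-[(tert-butyldimethylsilyl)oxy]-15-iodo-3-{[(4-methoxybenzyl)oxy]methyl}-6,10,14-trimethylpentadeca-6,10,14-trienoate
Product: 24 methyl (3R,6E,9R,10E,14E)-9-[(tert-butyldimethylsilyl)oxy]-3-(hydroxymethyl)-15-iodo-6,10,14-trimethylpentadeca-6,10,14-trienoate
Conditions: DDQ, CH2Cl2/pH 7 buffer, 0 °C; used at once
Reagents that add atoms: none
Why: Oxidative cleavage of the 4-methoxybenzyl ether (benzylic hydride abstraction, then hydrolysis of the oxocarbenium ion) under buffered conditions should leave the silyl ether, ester and alkenyl iodide alone, and immediate use keeps the hydroxyl from closing onto the ester.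

Step 15
Reactants: 24 methyl (3R,6E,9R,10E,14E)-9-[(tert-butyldimethylsilyl)oxy]-3-(hydroxymethyl)-15-iodo-6,10,14-trimethylpentadeca-6,10,14-trienoate
Product: 25 methyl (3R,6E,9R,10E,14E)-9-[(tert-butyldimethylsilyl)oxy]-3-formyl-15-iodo-6,10,14-trimethylpentadeca-6,10,14-trienoate
Conditions: Dess–Martin periodinane, NaHCO3, CH2Cl2, 0 °C to rt
Reagents that add atoms: none
Why: Dess–Martin oxidation under buffered, non-basic conditions should give the C2 aldehyde without epimerising C1 or touching the alkenyl iodide.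

Step 16
Reactants: 25 methyl (3R,6E,9R,10E,14E)-9-[(tert-butyldimethylsilyl)oxy]-3-formyl-15-iodo-6,10,14-trimethylpentadeca-6,10,14-trienoate
Product: 27 trans-fused lactone (1R,2R,9R,3E,7E,11E)-9-[(tert-butyldimethylsilyl)oxy]-17-norcembra-3,7,11-trien-16,2-olide, via chromium alkoxide 26 (not isolated)
Conditions: CrCl2 (6 equiv), (S)-N-[2-(4-isopropyl-4,5-dihydro-1,3-oxazol-2-yl)-6-methylphenyl]methanesulfonamide (6.6 equiv), Et3N (6.6 equiv), NiCl2(2,9-dimethyl-1,10-phenanthroline) (20 mol%), MeCN/THF, slow addition of 25 to 2 mM, rt, then 40 °C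
Reagents that add atoms: none
Why: Zerovalent nickel, formed from NiCl2 by divalent chromium, inserts into the C3–I bond with retention and passes the alkenyl group to trivalent chromium; the alkenylchromium adds only to the C2 aldehyde, and the trivalent chromium alkoxide 26 then attacks the C16 methyl ester four atoms away and expels methoxide. The closest known reaction type is the Nozaki–Hiyama–Kishi macrocyclisation of an alkenyl iodide onto an aldehyde under chiral sulfonamide–oxazoline control, coupled with the lactonisation that metal alkoxides of γ-hydroxy esters undergo. The 14-membered carbocycle closes by 14-exo-trig addition to the aldehyde carbonyl and the lactone by 5-exo-trig acyl substitution. C2 is the only new stereocentre and is set by the ligand on chromium, which should direct the alkenyl group to the Si face of the aldehyde because the two CH2 substituents on C1 give little 1,2-induction; the lactone forms with retention at C2 and is therefore trans-fused. The step needs aldehyde-over-ester chemoselectivity, an intact C1 stereocentre and retention of the E C3=C4 geometry, which the neutral organochromium and the configurationally stable alkenylmetal should secure, while the 1,4-relation of O2 and C16 allows only five-membered ring closure and high dilution suppresses oligomers.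

Step 17
Reactants: 27 trans-fused lactone (1R,2R,9R,3E,7E,11E)-9-[(tert-butyldimethylsilyl)oxy]-17-norcembra-3,7,11-trien-16,2-olide
Product: 28 15-[(dimethylamino)methyl] derivative of 27 (C15 epimers)
Conditions: LiN(i-Pr)2, THF, −78 °C; N,N-dimethylmethyleneiminium iodide, −78 °C to rt
Reagents that add atoms: N,N-dimethylmethyleneiminium iodide C[N+](C)=C.[I-]
Why: Mannich reaction of the lactone enolate with Eschenmoser's salt at C15, the only acidic position, brings in C17; the new C15 stereocentre is of no consequence because the next step removes it.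

Step 18
Reactants: 28 15-[(dimethylamino)methyl] derivative of 27 (C15 epimers)
Product: 30 (1R,2S,9R,3E,7E,11E)-9-[(tert-butyldimethylsilyl)oxy]cembra-3,7,11,15(17)-tetraen-16,2-olide, via ammonium iodide 29 (not isolated)
Conditions: MeI, MeOH, rt; concentrate; then NaHCO3 (aq)/CH2Cl2, rt
Reagents that add atoms: none
Why: N-Methylation followed by E1cB elimination of trimethylamine from the β-ammonio lactone under mild base should give the exocyclic C15=C17 alkene (the C2 descriptor changes from R to S by priority only).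

Step 19
Reactants: 30 (1R,2S,9R,3E,7E,11E)-9-[(tert-butyldimethylsilyl)oxy]cembra-3,7,11,15(17)-tetraen-16,2-olide
Product: 31 (1R,2S,9R,3E,7E,11E)-9-hydroxycembra-3,7,11,15(17)-tetraen-16,2-olide
Conditions: HF·pyridine, pyridine, THF, 0 °C to rt
Reagents that add atoms: none
Why: Buffered fluoride desilylation frees the C9 alcohol without adding a nucleophile to the α-methylene lactone.

Step 20
Reactants: 31 (1R,2S,9R,3E,7E,11E)-9-hydroxycembra-3,7,11,15(17)-tetraen-16,2-olide
Product: 32 (1R,2S,9R,3E,7E,11E)-9-acetoxycembra-3,7,11,15(17)-tetraen-16,2-olide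
Conditions: Ac2O, pyridine, DMAP (cat.), CH2Cl2, 0 °C
Reagents that add atoms: acetic anhydride CC(=O)OC(C)=O
Why: DMAP-catalysed acylation of the secondary allylic alcohol gives the C9 acetate with retention and completes the target.

**Compound list**

1 | 6-methylhept-5-en-2-one | CC(=O)CCC=C(C)C | starting material
2 | diethyl 6-methylhepta-1,5-dien-2-yl phosphate (enol phosphate) | C=C(CCC=C(C)C)OP(=O)(OCC)OCC | intermediate
3 | 6-methylhept-5-en-1-yne | C#CCCC=C(C)C | intermediate
4 | [(1E)-2,6-dimethylhepta-1,5-dien-1-yl]dimethylalane | C[Al](C)/C=C(\C)CCC=C(C)C | intermediate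
5 | (1E)-1-bromo-2,6-dimethylhepta-1,5-diene | Br/C=C(\C)CCC=C(C)C | intermediate
6 | (2E,6E)-7-bromo-2,6-dimethylhepta-2,6-dien-1-ol | OC/C(C)=C/CC/C(C)=C/Br | intermediate
7 | (2E,6E)-7-bromo-2,6-dimethylhepta-2,6-dienal | O=C/C(C)=C/CC/C(C)=C/Br | intermediate
8 | allenylboronic acid pinacol ester | C=C=CB1OC(C)(C)C(C)(C)O1 | starting material
9 | pinacol borate ester of 10 (boron on the C9 oxygen) | CC1(C)OB(O[C@H](CC#C)/C(C)=C/CC/C(C)=C/Br)OC1(C)C | intermediate
10 | (4R,5E,9E)-10-bromo-5,9-dimethyldeca-5,9-dien-1-yn-4-ol | C#CC[C@@H](O)/C(C)=C/CC/C(C)=C/Br | intermediate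
11 | tert-butyl{[(4R,5E,9E)-10-bromo-5,9-dimethyldeca-5,9-dien-1-yn-4-yl]oxy}dimethylsilane | C#CC[C@@H](O[Si](C)(C)C(C)(C)C)/C(C)=C/CC/C(C)=C/Br | intermediate
12 | tert-butyl{[(5R,6E,10E)-11-bromo-6,10-dimethylundeca-6,10-dien-2-yn-5-yl]oxy}dimethylsilane | CC#CC[C@@H](O[Si](C)(C)C(C)(C)C)/C(C)=C/CC/C(C)=C/Br | intermediate
13 | alkenylzirconocene chloride from 12 (Cp2ZrCl on C12, trans to C10; Cp drawn sigma-bonded) | C/C(=C\C[C@@H](O[Si](C)(C)C(C)(C)C)/C(C)=C/CC/C(C)=C/Br)[Zr](Cl)(C1C=CC=C1)C1C=CC=C1 | intermediate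
14 | tert-butyl{[(2E,5R,6E,10E)-11-bromo-2-iodo-6,10-dimethylundeca-2,6,10-trien-5-yl]oxy}dimethylsilane (fragment A) | C/C(I)=C\C[C@@H](O[Si](C)(C)C(C)(C)C)/C(C)=C/CC/C(C)=C/Br | intermediate
15 | (2E)-but-2-ene-1,4-diol | OC/C=C/CO | starting material
16 | (2E)-4-[(4-methoxybenzyl)oxy]but-2-en-1-ol | COc1ccc(COC/C=C/CO)cc1 | intermediate
17 | (2E)-4-[(4-methoxybenzyl)oxy]but-2-en-1-yl methyl carbonate | COC(=O)OC/C=C/COCc1ccc(OC)cc1 | intermediate
18 | dimethyl malonate | COC(=O)CC(=O)OC | starting material
19 | dimethyl 2-{(2R)-1-[(4-methoxybenzyl)oxy]but-3-en-2-yl}propanedioate | C=C[C@@H](COCc1ccc(OC)cc1)C(C(=O)OC)C(=O)OC | intermediate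
20 | methyl (3S)-3-{[(4-methoxybenzyl)oxy]methyl}pent-4-enoate (fragment B) | C=C[C@@H](COCc1ccc(OC)cc1)CC(=O)OC | intermediate
21 | methyl (3R)-5-(9-borabicyclo[3.3.1]nonan-9-yl)-3-{[(4-methoxybenzyl)oxy]methyl}pentanoate | COC(=O)C[C@H](COCc1ccc(OC)cc1)CCB1C2CCCC1CCC2 | intermediate
22 | methyl (3R,6E,9R,10E,14E)-15-bromo-9-[(tert-butyldimethylsilyl)oxy]-3-{[(4-methoxybenzyl)oxy]methyl}-6,10,14-trimethylpentadeca-6,10,14-trienoate | COC(=O)C[C@H](COCc1ccc(OC)cc1)CC/C(C)=C/C[C@@H](O[Si](C)(C)C(C)(C)C)/C(C)=C/CC/C(C)=C/Br | intermediate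
23 | methyl (3R,6E,9R,10E,14E)-9-[(tert-butyldimethylsilyl)oxy]-15-iodo-3-{[(4-methoxybenzyl)oxy]methyl}-6,10,14-trimethylpentadeca-6,10,14-trienoate | COC(=O)C[C@H](COCc1ccc(OC)cc1)CC/C(C)=C/C[C@@H](O[Si](C)(C)C(C)(C)C)/C(C)=C/CC/C(C)=C/I | intermediate
24 | methyl (3R,6E,9R,10E,14E)-9-[(tert-butyldimethylsilyl)oxy]-3-(hydroxymethyl)-15-iodo-6,10,14-trimethylpentadeca-6,10,14-trienoate | COC(=O)C[C@H](CO)CC/C(C)=C/C[C@@H](O[Si](C)(C)C(C)(C)C)/C(C)=C/CC/C(C)=C/I | intermediate
25 | methyl (3R,6E,9R,10E,14E)-9-[(tert-butyldimethylsilyl)oxy]-3-formyl-15-iodo-6,10,14-trimethylpentadeca-6,10,14-trienoate (open chain: C2 aldehyde, C16 ester, C3 iodide) | O=C[C@@H](CC(=O)OC)CC/C(C)=C/C[C@@H](O[Si](C)(C)C(C)(C)C)/C(C)=C/CC/C(C)=C/I | intermediate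
26 | chromium alkoxide of methyl 2-[(1R,2R,3E,7E,9R,11E)-9-[(tert-butyldimethylsilyl)oxy]-2-hydroxy-4,8,12-trimethylcyclotetradeca-3,7,11-trien-1-yl]acetate (drawn as the CrCl2 alkoxide, ligand omitted) | COC(=O)C[C@H]1CC/C(C)=C/C[C@@H](O[Si](C)(C)C(C)(C)C)/C(C)=C/CC/C(C)=C/[C@@H]1O[Cr](Cl)Cl | intermediate
27 | (1R,2R,9R,3E,7E,11E)-9-[(tert-butyldimethylsilyl)oxy]-17-norcembra-3,7,11-trien-16,2-olide (14-membered carbocycle trans-fused at C1/C2 to a γ-butyrolactone) | C1C(=O)O[C@H]2/C=C(\C)CC/C=C(\C)[C@H](O[Si](C)(C)C(C)(C)C)C/C=C(\C)CC[C@H]12 | intermediate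
28 | 15-[(dimethylamino)methyl] derivative of 27, (1R,2R,9R), mixture of C15 epimers | CN(C)CC1C(=O)O[C@H]2/C=C(\C)CC/C=C(\C)[C@H](O[Si](C)(C)C(C)(C)C)C/C=C(\C)CC[C@H]12 | intermediate
29 | trimethylammonium iodide obtained from 28 by N-methylation | C[N+](C)(C)CC1C(=O)O[C@H]2/C=C(\C)CC/C=C(\C)[C@H](O[Si](C)(C)C(C)(C)C)C/C=C(\C)CC[C@H]12.[I-] | intermediate
30 | (1R,2S,9R,3E,7E,11E)-9-[(tert-butyldimethylsilyl)oxy]cembra-3,7,11,15(17)-tetraen-16,2-olide | C=C1C(=O)O[C@H]2/C=C(\C)CC/C=C(\C)[C@H](O[Si](C)(C)C(C)(C)C)C/C=C(\C)CC[C@H]12 | intermediate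
31 | (1R,2S,9R,3E,7E,11E)-9-hydroxycembra-3,7,11,15(17)-tetraen-16,2-olide | C=C1C(=O)O[C@H]2/C=C(\C)CC/C=C(\C)[C@H](O)C/C=C(\C)CC[C@H]12 | intermediate
32 | (1R,2S,9R,3E,7E,11E)-9-acetoxycembra-3,7,11,15(17)-tetraen-16,2-olide (CNP0129197.1) | C=C1C(=O)O[C@H]2/C=C(\C)CC/C=C(\C)[C@H](OC(C)=O)C/C=C(\C)CC[C@H]12 | target

**Step count**

Total steps: 20. Longest linear sequence: 16 (steps 1–7, then 12–20); the fragment B branch is steps 8–11.

**Steps most likely to fail**

Step 16. The ligand may not override the conformational preferences of the closing 14-membered ring, so that face selectivity at the C2 aldehyde is insufficient, and the alkoxide may stall before lactone closure. The fallback sets out from 25 and cyclises without the chiral ligand (CrCl2, NiCl2 cat., DMSO/THF, high dilution), which should give 27 together with its C2 epimer. The separated cis-fused (1R,2S,9R)-9-[(tert-butyldimethylsilyl)oxy]-17-norcembra-3,7,11-trien-16,2-olide F1 is opened with LiOH in THF/H2O to 2-[(1R,2S,3E,7E,9R,11E)-9-[(tert-butyldimethylsilyl)oxy]-2-hydroxy-4,8,12-trimethylcyclotetradeca-3,7,11-trien-1-yl]acetic acid F2. Mitsunobu lactonisation of F2 (PPh3, diisopropyl azodicarboxylate, THF, 0 °C) lets the carboxylate displace the activated C2 oxygen with inversion, and the route is rejoined at 27.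

Step 13. Halogen exchange at the trisubstituted alkenyl carbon may stop at an equilibrium mixture that is hard to separate, and iodide at 110 °C may demethylate the ester. The fallback sets out from 22 and uses Pd(PPh3)4-catalysed stannylation with hexamethylditin (toluene, 90 °C) to give methyl (3R,6E,9R,10E,14E)-9-[(tert-butyldimethylsilyl)oxy]-3-{[(4-methoxybenzyl)oxy]methyl}-6,10,14-trimethyl-15-(trimethylstannyl)pentadeca-6,10,14-trienoate F3. Iododestannylation of F3 with I2 in CH2Cl2 at 0 °C, with retention, returns to the route at 23.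

Step 14. The freed C2 hydroxyl may close onto the C16 methyl ester before it can be oxidised. The fallback sets out from 23: after DDQ cleavage the crude is deliberately closed with camphorsulfonic acid to the stable (4R)-4-[(3E,6R,7E,11E)-6-[(tert-butyldimethylsilyl)oxy]-12-iodo-3,7,11-trimethyldodeca-3,7,11-trien-1-yl]dihydrofuran-2(3H)-one F4. F4 is opened with one equivalent of NaOH (THF/H2O) to sodium (3R,6E,9R,10E,14E)-9-[(tert-butyldimethylsilyl)oxy]-3-(hydroxymethyl)-15-iodo-6,10,14-trimethylpentadeca-6,10,14-trienoate F5. After drying, the carboxylate of F5 is methylated with MeI in DMF to regenerate 24 in solution, Dess–Martin periodinane is added to the same flask, and the route is rejoined at 25.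

**Further compounds**

F1 | step 16 | (1R,2S,9R,3E,7E,11E)-9-[(tert-butyldimethylsilyl)oxy]-17-norcembra-3,7,11-trien-16,2-olide (cis-fused C2 epimer of 27) | C1C(=O)O[C@@H]2/C=C(\C)CC/C=C(\C)[C@H](O[Si](C)(C)C(C)(C)C)C/C=C(\C)CC[C@H]12
F2 | step 16 | 2-[(1R,2S,3E,7E,9R,11E)-9-[(tert-butyldimethylsilyl)oxy]-2-hydroxy-4,8,12-trimethylcyclotetradeca-3,7,11-trien-1-yl]acetic acid | OC(=O)C[C@H]1CC/C(C)=C/C[C@@H](O[Si](C)(C)C(C)(C)C)/C(C)=C/CC/C(C)=C/[C@H]1O
F3 | step 13 | methyl (3R,6E,9R,10E,14E)-9-[(tert-butyldimethylsilyl)oxy]-3-{[(4-methoxybenzyl)oxy]methyl}-6,10,14-trimethyl-15-(trimethylstannyl)pentadeca-6,10,14-trienoate | COC(=O)C[C@H](COCc1ccc(OC)cc1)CC/C(C)=C/C[C@@H](O[Si](C)(C)C(C)(C)C)/C(C)=C/CC/C(C)=C/[Sn](C)(C)C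
F4 | step 14 | (4R)-4-[(3E,6R,7E,11E)-6-[(tert-butyldimethylsilyl)oxy]-12-iodo-3,7,11-trimethyldodeca-3,7,11-trien-1-yl]dihydrofuran-2(3H)-one | O=C1C[C@@H](CC/C(C)=C/C[C@@H](O[Si](C)(C)C(C)(C)C)/C(C)=C/CC/C(C)=C/I)CO1
F5 | step 14 | sodium (3R,6E,9R,10E,14E)-9-[(tert-butyldimethylsilyl)oxy]-3-(hydroxymethyl)-15-iodo-6,10,14-trimethylpentadeca-6,10,14-trienoate | [Na+].[O-]C(=O)C[C@H](CO)CC/C(C)=C/C[C@@H](O[Si](C)(C)C(C)(C)C)/C(C)=C/CC/C(C)=C/I
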